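starting material 0.64 M; second substrate 0.640 M; free catalyst 19 mM; impurity 6.6 mM; added ligand 11 mM

    second substrate + free catalyst ⇌ catalyst intermediate B (K1 = 1.3 M⁻¹, k1 = 1.4 M⁻¹ min⁻¹)
    free catalyst + impurity → spent catalyst (k2 = 680 M⁻¹ min⁻¹)
    catalyst intermediate A → free catalyst + target (k3 = 0.74 min⁻¹)
    free catalyst + added ligand ⇌ idle complex, settled at all times (K4 = 3300 M⁻¹)
    starting material + free catalyst ⇌ catalyst intermediate A (K5 = 5.0 M⁻¹, k5 = 0.73 M⁻¹ min⁻¹)
    catalyst intermediate B → free catalyst + second product (k6 = 5.3 min⁻¹)

- the form that holds most of the catalyst when 10% of the starting material are converted (idle complex / free catalyst / catalyst intermediate A / spent catalyst / catalyst intermediate B)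
- its share of the catalyst then
- factor on the rate of making target when 10% of the starting material are converted if free catalyst is charged twice over
- factor on the rate when 10% of the starting material are converted if free catalyst is charged at 200 mM instead

At late times the impurity has no way back: this flask charges more catalyst than impurity and that step runs one way, so spent catalyst must end at 34.7% of the charge. Whether the next run should double the catalyst hangs on what stands beyond that loss. With both intermediates in steady state and both substrates as charged, each free catalyst keeps 0.527 of intermediate A and 0.141 of intermediate B beside it, so the round holds 1.67 times the free catalyst. Balancing the round against the added ligand puts free catalyst at 9.44% of the charge, so free catalyst, the resting state of the round, holds more of the catalyst than intermediate A. That makes 15.7%: the working share, the part of the charge standing as free catalyst and both intermediates after impurity and ligand have taken theirs. Idle complex keeps 49.5%.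

This state comes early, because 10% conversion is reckoned to take 1.52 h, and the impurity's half-life at that free catalyst, 0.569 min, is far shorter. In the doubled flask the same balance puts free catalyst at 32.6% of its charge, so the rate should rise by a factor of 6.91, and the reckoning by hand speaks for doubling in the next run. For 200 mM the sum gives 61.0, but it takes the starting material as charged, while intermediate A on that sum holds 9.01% of it, just less than the 10% looked at, so the reckoning stops short of committing to that figure.

The forecast names idle complex at 50% with factors 7 and 48, the second differing from the uncommitted sum above, “because binding into intermediate A uses up much of the 10% conversion”.

The flask reached 10% conversion at 1.56 h, with idle complex holding 49.8% of the catalyst and the factors at 7.03 and 47.9. By 0.150 h the impurity stood at 0% and spent catalyst at 34.7%, while free catalyst and both intermediates together stood at 15.7%. Both rounds then ran on that catalyst, and by 1.50 h target had reached 9.49% with idle complex at 49.7%. With free catalyst charged twice over, the working share reckons at 54.4% of that charge, and the factor on the rate came to 7.03.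

All constants are made up; the run is a simulation.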